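How much of the solid substrate ends as target, when undissolved solid destroys target?

solid substrate 0.10 M; coupling partner 2.00 equiv; time 20 h

- at 20 h, what has stopped the reaction, if anything has (for what has run out or reacted, a solid counts together with what of it has only dissolved) (the coupling partner has run out first / it is still moving / all of the solid substrate has reacted)
- part of the solid substrate that has turned into other species by 20 h (what has only dissolved does not count)
- how much target there is at 20 h, in percent of the solid substrate charged
- how much side product there is at 20 h, in percent of the solid substrate charged
- amount of target if the flask were left three thousand times as long, in percent of the solid substrate charged

- in percentages every species weighs as the solid substrate in it: one side product counts as two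
- for target the solid product is counted in
- as a solid, counted per litre of solution: solid substrate, solid product
- at the start none of the solid substrate is in solution
- what has only dissolved of solid substrate counts as not reacted
- the reaction counts as stopped when no species that holds the solid substrate changes by six tenths of a point or more over the second half of the time
- run time (flask): 20 h

    solid product ⇌ target, rate k1*(cs1 - [target]) while solid is left; crystals form when [target] > cs1 (cs1 = 6.0 mM, k1 = 0.00970 s⁻¹)
    dissolved substrate + coupling partner → target (k2 = 0.00209 M⁻¹ s⁻¹)
    solid substrate + target → side product (k3 = 0.0128 M⁻¹ s⁻¹)
    solid substrate ⇌ dissolved substrate, rate k4*(cs4 - [dissolved substrate]) while solid is left; crystals form when [dissolved substrate] > cs4 (cs4 = 49 mM, k4 = 8.89 × 10⁻⁵ s⁻¹)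

First, how fast does material enter? Dissolved substrate couples with a half-life of 0.46 h, shorter than the time. So its level A soon balances dissolving against coupling, at 8.59 mM. With the coupling partner as charged, target is made at a feed F of 12.9 mM h⁻¹.

Second, what becomes of that feed? Beside the full charge of solid, target has a half-life of 0.15 h, shorter than that of dissolved substrate. The side reaction therefore first keeps pace with F. Replace the dissolved target curve by its solubility as a mean. Pace then holds down to a hand-over level L of solid, which is F divided by the side-reaction constant and the solubility: 46.8 mM.

Third, what does each stage cost? Above L, dissolved material first fills A and the target solubility. The remaining solid loss splits evenly between dissolving and the side reaction, giving 19.3 mM side product. Below L, solid reaches zero after 2.51 h, and dissolving takes its share, so the side reaction gets L(1 − ln 2), or 14.4 mM.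

Side product counts double, so this reckoning gives 67.3% side product and 32.7% target. Solid reaches zero near 5.13 h. Once the dissolved remainder has coupled as well, 33.2% of the coupling partner is used.

In the forecast, all of the solid substrate has reacted, with conversion 100%, target 34% and side product 66%, a little apart from this reckoning, and 34% at long times, since “nothing consumes the target once the solid has gone”.

The flask gives all of the solid substrate has reacted, target 31.9%, side product 68.1%, conversion 100% and long-time target 31.9%. The reckoned target stands 0.80 percentage points above it.

Target is lost because solid waits beside it while dissolving takes hours: target reaches >99.9% without the side reaction and 89.7% without the dissolving time. In this flask at 2.00 h, solid stands at 58.2 mM, above L, with solid product at 0%. In the neighbour charged with 0.060 M, L is 41.9 mM, and the charge less its pools is 41.2 mM, so the upper stage vanishes. L then gives 42.9% side product, and that neighbour shows 47.0%.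

The constants stand for no real mixture; the flask was simulated.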